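**Plan**

- Locants: benzofuran numbering (O1, C2, C3, C3a, C4–C7, C7a) for arene ring A and dihydrofuran ring B; C1'–C6' for cyclohexene ring C (C1' on C2, diol at C3'/C4').
- Retrosynthesis: C7–OMe goes back to C7–B; O1–C7a and C7–B are then cut together to a 2-fluoroaryl carbinol; C2–C3 is cut as a syn-aldol between an arylacetyl imide and a ring C enal; the C5–side-chain bond is cut to an aryl bromide and a propargyl silyl ether; C1'=C2' is cut to a dialdehyde.
- Enabling feature: ring A carries oxygen on the neighbouring carbons C7a (O1 of ring B) and C7 (OMe). These are the two carbons of a C7–C7a aryne, which the internal C2 alkoxide and then an external boron electrophile can functionalise one after the other.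
- Forward order: ring C first (steps 1–6), then the arylacetyl imide on ring A (steps 7–9), union by the aldol (step 10), ring B last (step 13), then B → OH → OMe and deprotection.
- Stereochemistry: C3' and C4' are C4 and C3 of 2-deoxy-L-ribose. C2 and C3 come from the (S)-4-benzyloxazolidinone boron aldol; the syn adduct becomes 2,3-trans because ring closure leaves the C2–O bond intact.

Key step: step 13

Assumption: ring C is taken from 2-deoxy-L-ribose because only the L-erythro diol maps onto (3'S,4'R) with the sugar C1/C2 as the two ring methylenes; shikimate- or quinate-derived material would give the enantiomeric diol.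

Abbreviations: TBS = tert-butyldimethylsilyl; Tr = triphenylmethyl; "acetonide ring C unit" = (3aS,7aR)-2,2-dimethyl-3a,6,7,7a-tetrahydro-1,3-benzodioxol-5-yl.

**Route**

Step 1
Reactants: 1 2-deoxy-L-ribose
Product: 2 2-deoxy-3,4-O-isopropylidene-L-erythro-pentopyranose (anomeric mixture)
Conditions: 2-methoxypropene, PPTS (cat.), DMF, 0 °C → rt
Reagents that add atoms: 2-methoxypropene, COC(C)=C
Why: Acid-catalysed acetonide formation takes the cis-3,4-diol of the pyranose form, as is usual for 2-deoxypentoses, and leaves the hemiacetal carbon free.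

Step 2
Reactants: 2 2-deoxy-3,4-O-isopropylidene-L-erythro-pentopyranose
Product: 3 ethyl (2E)-4-[(4R,5S)-5-(hydroxymethyl)-2,2-dimethyl-1,3-dioxolan-4-yl]but-2-enoate
Conditions: Ph3P=CHCO2Et, PhCO2H (cat.), THF, reflux
Reagents that add atoms: ethyl (triphenylphosphoranylidene)acetate, CCOC(=O)C=P(c1ccccc1)(c1ccccc1)c1ccccc1
Why: Wittig olefination with a stabilised ylide intercepts the open-chain aldehyde in equilibrium with the lactol and should give the E-enoate while releasing the C5 hydroxyl.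

Step 3
Reactants: 3 ethyl (2E)-4-[(4R,5S)-5-(hydroxymethyl)-2,2-dimethyl-1,3-dioxolan-4-yl]but-2-enoate
Product: 4 ethyl 4-[(4R,5S)-5-(hydroxymethyl)-2,2-dimethyl-1,3-dioxolan-4-yl]butanoate
Conditions: H2 (1 atm), 10% Pd/C, EtOAc, rt
Reagents that add atoms: none
Why: Catalytic hydrogenation saturates only the conjugated alkene; ester, acetonide and alcohol are inert.

Step 4
Reactants: 4 ethyl 4-[(4R,5S)-5-(hydroxymethyl)-2,2-dimethyl-1,3-dioxolan-4-yl]butanoate
Product: 5 4-[(4R,5S)-5-(hydroxymethyl)-2,2-dimethyl-1,3-dioxolan-4-yl]butan-1-ol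
Conditions: LiAlH4, THF, 0 °C; H2O/NaOH work-up
Reagents that add atoms: none
Why: LiAlH4 reduction of the ester to the primary alcohol is routine and the acetonide is stable to hydride.

Step 5
Reactants: 5 4-[(4R,5S)-5-(hydroxymethyl)-2,2-dimethyl-1,3-dioxolan-4-yl]butan-1-ol
Product: 6 4-[(4R,5R)-5-formyl-2,2-dimethyl-1,3-dioxolan-4-yl]butanal
Conditions: TEMPO (0.2 equiv), PhI(OAc)2 (2.5 equiv), CH2Cl2, rt; used crude
Reagents that add atoms: none
Why: Oxoammonium (TEMPO) oxidation stops at the aldehyde for both primary alcohols and, being base-free, should not epimerise the α-alkoxy aldehyde.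

Step 6
Reactants: 6 4-[(4R,5R)-5-formyl-2,2-dimethyl-1,3-dioxolan-4-yl]butanal
Product: 7 (3aS,7aR)-2,2-dimethyl-3a,6,7,7a-tetrahydro-1,3-benzodioxole-5-carbaldehyde
Conditions: Bn2NH·CF3CO2H (0.5 equiv), toluene, 50 °C
Reagents that add atoms: none
Why: In this amine-salt-mediated intramolecular aldol condensation the enamine of the unbranched aldehyde adds to the α-alkoxy aldehyde (6-enolexo) and the aldol loses water to the conjugated enal, whereas the alternative aldol has no α-hydrogen left and can only revert; both stereocentres are untouched.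

Step 7
Reactants: 8 2-(5-bromo-2-fluorophenyl)acetic acid; 9 tert-butyldimethyl(prop-2-yn-1-yloxy)silane
Product: 10 2-[5-(3-TBSO-prop-1-yn-1-yl)-2-fluorophenyl]acetic acid
Conditions: Pd(PPh3)2Cl2 (3 mol %), CuI (6 mol %), Et3N, DMF, 70 °C; citric acid work-up
Reagents that add atoms: none
Why: Sonogashira coupling engages the aryl bromide (the C–F bond is inert to zerovalent palladium here) while the acid is carried as its triethylammonium salt.

Step 8
Reactants: 10 2-[5-(3-TBSO-prop-1-yn-1-yl)-2-fluorophenyl]acetic acid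
Product: 11 2-[5-(3-TBSO-propyl)-2-fluorophenyl]acetic acid
Conditions: H2 (1 atm), 10% Pd/C, EtOAc, rt
Reagents that add atoms: none
Why: Hydrogenation of the alkyne to the alkane in an aprotic solvent should leave the silyl ether and the aryl fluoride intact.

Step 9
Reactants: 11 2-[5-(3-TBSO-propyl)-2-fluorophenyl]acetic acid; 12 (S)-4-benzyl-1,3-oxazolidin-2-one
Product: 14 (4S)-4-benzyl-3-{[5-(3-TBSO-propyl)-2-fluorophenyl]acetyl}-1,3-oxazolidin-2-one, via mixed pivalic anhydride 13 (not isolated)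
Conditions: t-BuCOCl, Et3N, THF, −20 °C; then LiCl, 12, −20 °C → rt
Reagents that add atoms: none
Why: N-acylation of the oxazolidinone through the mixed pivalic anhydride with LiCl/Et3N activation is the standard mild route to arylacetyl imides.

Step 10
Reactants: 14 (4S)-4-benzyl-3-{[5-(3-TBSO-propyl)-2-fluorophenyl]acetyl}-1,3-oxazolidin-2-one; 7 (3aS,7aR)-2,2-dimethyl-3a,6,7,7a-tetrahydro-1,3-benzodioxole-5-carbaldehyde
Product: 16 (4S)-4-benzyl-3-{(2S,3S)-2-[5-(3-TBSO-propyl)-2-fluorophenyl]-3-hydroxy-3-(acetonide ring C unit)propanoyl}-1,3-oxazolidin-2-one, via Z boron enolate 15 (not isolated)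
Conditions: n-Bu2BOTf, i-Pr2NEt, CH2Cl2, −78 → 0 °C; 7, −78 → 0 °C; pH 7 buffer, MeOH, 30% H2O2, 0 °C
Reagents that add atoms: none
Why: In this Evans boron aldol the Z-enolate reacts through a chair Zimmerman–Traxler transition state on the face opposite the benzyl group of the auxiliary, which should give the (2S,3S) syn adduct, i.e. C3 (R) and C2 (S) of the target, with the remote stereocentres of 7 not expected to override reagent control.

Step 11
Reactants: 16 the (2S,3S) aldol adduct
Product: 17 (1S,2R)-2-[5-(3-TBSO-propyl)-2-fluorophenyl]-1-(acetonide ring C unit)propane-1,3-diol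
Conditions: LiBH4, MeOH (2 equiv), THF, 0 °C
Reagents that add atoms: none
Why: Reductive removal of the auxiliary with LiBH4 gives the 1,3-diol without touching the stereocentres and returns the oxazolidinone.

Step 12
Reactants: 17 (1S,2R)-2-[5-(3-TBSO-propyl)-2-fluorophenyl]-1-(acetonide ring C unit)propane-1,3-diol
Product: 18 (1S,2R)-2-[5-(3-TBSO-propyl)-2-fluorophenyl]-1-(acetonide ring C unit)-3-(trityloxy)propan-1-ol
Conditions: TrCl, Et3N, DMAP (cat.), CH2Cl2, rt
Reagents that add atoms: trityl chloride, ClC(c1ccccc1)(c1ccccc1)c1ccccc1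
Why: Tritylation is selective for the primary hydroxyl over the hindered secondary allylic one, and a trityl ether, unlike a silyl ether, cannot migrate to the neighbouring alkoxide in the next step.

Step 13
Reactants: 18 (1S,2R)-2-[5-(3-TBSO-propyl)-2-fluorophenyl]-1-(acetonide ring C unit)-3-(trityloxy)propan-1-ol; 19 2-isopropoxy-4,4,5,5-tetramethyl-1,3,2-dioxaborolane
Product: 23 2-{(2S,3R)-5-(3-TBSO-propyl)-2-(acetonide ring C unit)-3-[(trityloxy)methyl]-2,3-dihydro-1-benzofuran-7-yl}-4,4,5,5-tetramethyl-1,3,2-dioxaborolane, via ortho-lithiated alkoxide 20 (not isolated), via aryne alkoxide 21 (not isolated), via C7 aryllithium 22 (not isolated)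
Conditions: s-BuLi (2.2 equiv), THF, −78 °C, 1 h; −78 → −20 °C; then −78 °C, 19 (3 equiv), → rt; aq. NH4Cl
Reagents that add atoms: none
Why: The first equivalent of s-BuLi makes the C2 lithium alkoxide and the second removes H7, the only hydrogen ortho to fluorine, to give 20, which loses LiF on warming to give the C7–C7a aryne 21. The alkoxide then adds in the ring plane to the nearer aryne carbon C7a in a five-membered exo closure (attack at C7 would need a bridged ring), which forms O1–C7a and ring B and leaves the carbanion at C7 (22); i-PrOBpin converts it into the borate and, after work-up, boronate 23. The closest known reaction type is the base-induced benzyne ring closure of ortho-halophenylalkyl alkoxides and amides with electrophilic quench of the resulting aryl anion. No stereocentre is formed: the C2–O and C3–C bonds are not broken, so the syn aldol relationship becomes 2,3-trans. The step needs one lithiation site and one nucleophile: fluorine acidifies only H7, the tether length fixes addition at C7a, and the trityl ether keeps the primary oxygen (which could close an isomeric five-membered ring) masked.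

Step 14
Reactants: 23 the C7 pinacol boronate
Product: 24 (2S,3R)-5-(3-TBSO-propyl)-2-(acetonide ring C unit)-3-[(trityloxy)methyl]-2,3-dihydro-1-benzofuran-7-ol
Conditions: NaBO3·4H2O (5 equiv), THF/H2O (1:1), rt
Reagents that add atoms: sodium perborate tetrahydrate, [Na+].[Na+].O[B-]1(O)OO[B-](O)(O)OO1
Why: Perborate oxidation of the aryl boronate (1,2-aryl shift from boron to oxygen) gives the phenol under conditions that should spare the alkene, the acetal and both ethers.

Step 15
Reactants: 24 the C7 phenol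
Product: 25 (2S,3R)-5-(3-TBSO-propyl)-7-methoxy-2-(acetonide ring C unit)-3-[(trityloxy)methyl]-2,3-dihydro-1-benzofuran
Conditions: MeI, K2CO3, acetone, 40 °C
Reagents that add atoms: iodomethane, CI
Why: Williamson O-methylation of the phenoxide is selective because no other acidic site is present.

Step 16
Reactants: 25 the protected methyl ether
Product: 26 (1R,2S)-4-[(2S,3R)-3-(hydroxymethyl)-5-(3-hydroxypropyl)-7-methoxy-2,3-dihydro-1-benzofuran-2-yl]cyclohex-3-ene-1,2-diol
Conditions: 1 M aq. HCl, THF, rt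
Reagents that add atoms: none
Why: Aqueous acid hydrolyses the acetonide and cleaves the trityl and primary silyl ethers, while the dilute, weakly nucleophilic medium should leave the allylic C2–O1 and C3'–O bonds intact.

**Compound list**

1 | 2-deoxy-L-ribose | O=CC[C@@H](O)[C@@H](O)CO | starting material
2 | 2-deoxy-3,4-O-isopropylidene-L-erythro-pentopyranose | OC1C[C@H]2OC(C)(C)O[C@H]2CO1 | intermediate
3 | ethyl (2E)-4-[(4R,5S)-5-(hydroxymethyl)-2,2-dimethyl-1,3-dioxolan-4-yl]but-2-enoate | CCOC(=O)/C=C/C[C@H]1OC(C)(C)O[C@H]1CO | intermediate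
4 | ethyl 4-[(4R,5S)-5-(hydroxymethyl)-2,2-dimethyl-1,3-dioxolan-4-yl]butanoate | CCOC(=O)CCC[C@H]1OC(C)(C)O[C@H]1CO | intermediate
5 | 4-[(4R,5S)-5-(hydroxymethyl)-2,2-dimethyl-1,3-dioxolan-4-yl]butan-1-ol | OCCCC[C@H]1OC(C)(C)O[C@H]1CO | intermediate
6 | 4-[(4R,5R)-5-formyl-2,2-dimethyl-1,3-dioxolan-4-yl]butanal | O=CCCC[C@H]1OC(C)(C)O[C@H]1C=O | intermediate
7 | (3aS,7aR)-2,2-dimethyl-3a,6,7,7a-tetrahydro-1,3-benzodioxole-5-carbaldehyde | O=CC1=C[C@@H]2OC(C)(C)O[C@@H]2CC1 | intermediate
8 | 2-(5-bromo-2-fluorophenyl)acetic acid | OC(=O)Cc1cc(Br)ccc1F | starting material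
9 | tert-butyldimethyl(prop-2-yn-1-yloxy)silane | C#CCO[Si](C)(C)C(C)(C)C | starting material
10 | 2-[5-(3-TBSO-prop-1-yn-1-yl)-2-fluorophenyl]acetic acid | OC(=O)Cc1cc(C#CCO[Si](C)(C)C(C)(C)C)ccc1F | intermediate
11 | 2-[5-(3-TBSO-propyl)-2-fluorophenyl]acetic acid | OC(=O)Cc1cc(CCCO[Si](C)(C)C(C)(C)C)ccc1F | intermediate
12 | (S)-4-benzyl-1,3-oxazolidin-2-one | O=C1OC[C@H](Cc2ccccc2)N1 | starting material
13 | mixed anhydride of 11 with pivalic acid | CC(C)(C)C(=O)OC(=O)Cc1cc(CCCO[Si](C)(C)C(C)(C)C)ccc1F | intermediate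
14 | (4S)-4-benzyl-3-{[5-(3-TBSO-propyl)-2-fluorophenyl]acetyl}-1,3-oxazolidin-2-one | O=C(Cc1cc(CCCO[Si](C)(C)C(C)(C)C)ccc1F)N1[C@@H](Cc2ccccc2)COC1=O | intermediate
15 | Z-dibutylboron enolate of 14 | CCCCB(CCCC)O/C(=C\c1cc(CCCO[Si](C)(C)C(C)(C)C)ccc1F)N1[C@@H](Cc2ccccc2)COC1=O | intermediate
16 | (4S)-4-benzyl-3-{(2S,3S)-2-[5-(3-TBSO-propyl)-2-fluorophenyl]-3-hydroxy-3-(acetonide ring C unit)propanoyl}-1,3-oxazolidin-2-one | O=C([C@@H](c1cc(CCCO[Si](C)(C)C(C)(C)C)ccc1F)[C@H](O)C1=C[C@@H]2OC(C)(C)O[C@@H]2CC1)N1[C@@H](Cc2ccccc2)COC1=O | intermediate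
17 | (1S,2R)-2-[5-(3-TBSO-propyl)-2-fluorophenyl]-1-(acetonide ring C unit)propane-1,3-diol | OC[C@@H](c1cc(CCCO[Si](C)(C)C(C)(C)C)ccc1F)[C@H](O)C1=C[C@@H]2OC(C)(C)O[C@@H]2CC1 | intermediate
18 | (1S,2R)-2-[5-(3-TBSO-propyl)-2-fluorophenyl]-1-(acetonide ring C unit)-3-(trityloxy)propan-1-ol | O(C[C@@H](c1cc(CCCO[Si](C)(C)C(C)(C)C)ccc1F)[C@H](O)C1=C[C@@H]2OC(C)(C)O[C@@H]2CC1)C(c1ccccc1)(c1ccccc1)c1ccccc1 | intermediate
19 | 2-isopropoxy-4,4,5,5-tetramethyl-1,3,2-dioxaborolane | CC(C)OB1OC(C)(C)C(C)(C)O1 | starting material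
20 | C7-lithiated lithium alkoxide of 18 | O(C[C@@H](c1cc(CCCO[Si](C)(C)C(C)(C)C)cc([Li])c1F)[C@H](O[Li])C1=C[C@@H]2OC(C)(C)O[C@@H]2CC1)C(c1ccccc1)(c1ccccc1)c1ccccc1 | intermediate
21 | C7–C7a aryne lithium alkoxide | O(C[C@@H](C1=CC(CCCO[Si](C)(C)C(C)(C)C)=CC#C1)[C@H](O[Li])C1=C[C@@H]2OC(C)(C)O[C@@H]2CC1)C(c1ccccc1)(c1ccccc1)c1ccccc1 | intermediate
22 | 7-lithio-(2S,3R)-dihydrobenzofuran | [Li]c1cc(CCCO[Si](C)(C)C(C)(C)C)cc2c1O[C@H](C1=C[C@@H]3OC(C)(C)O[C@@H]3CC1)[C@H]2COC(c1ccccc1)(c1ccccc1)c1ccccc1 | intermediate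
23 | 2-{(2S,3R)-5-(3-TBSO-propyl)-2-(acetonide ring C unit)-3-[(trityloxy)methyl]-2,3-dihydro-1-benzofuran-7-yl}-4,4,5,5-tetramethyl-1,3,2-dioxaborolane | CC1(C)OB(c2cc(CCCO[Si](C)(C)C(C)(C)C)cc3c2O[C@H](C2=C[C@@H]4OC(C)(C)O[C@@H]4CC2)[C@H]3COC(c2ccccc2)(c2ccccc2)c2ccccc2)OC1(C)C | intermediate
24 | (2S,3R)-5-(3-TBSO-propyl)-2-(acetonide ring C unit)-3-[(trityloxy)methyl]-2,3-dihydro-1-benzofuran-7-ol | Oc1cc(CCCO[Si](C)(C)C(C)(C)C)cc2c1O[C@H](C1=C[C@@H]3OC(C)(C)O[C@@H]3CC1)[C@H]2COC(c1ccccc1)(c1ccccc1)c1ccccc1 | intermediate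
25 | (2S,3R)-5-(3-TBSO-propyl)-7-methoxy-2-(acetonide ring C unit)-3-[(trityloxy)methyl]-2,3-dihydro-1-benzofuran | COc1cc(CCCO[Si](C)(C)C(C)(C)C)cc2c1O[C@H](C1=C[C@@H]3OC(C)(C)O[C@@H]3CC1)[C@H]2COC(c1ccccc1)(c1ccccc1)c1ccccc1 | intermediate
26 | (1R,2S)-4-[(2S,3R)-3-(hydroxymethyl)-5-(3-hydroxypropyl)-7-methoxy-2,3-dihydro-1-benzofuran-2-yl]cyclohex-3-ene-1,2-diol | COc1cc(CCCO)cc2c1O[C@H](C1=C[C@H](O)[C@H](O)CC1)[C@H]2CO | target

**Count and risks**

Total steps: 16. Longest linear sequence: 13 steps (steps 1–6, then 10–16).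

Step 13 is the most exposed. s-BuLi may add to the aryne in competition with the alkoxide, or the C7 anion may be lost by proton transfer before borylation. The fallback sets out from 18 and separates ring closure from C–B bond formation. Lithium 2,2,6,6-tetramethylpiperidide (3 equiv, THF, −78 → 0 °C) is a non-nucleophilic base for the same fluorine-directed lithiation, LiF loss and alkoxide addition. The aryl anion is then deliberately protonated (by the amine formed and on quench) to give the 7-unsubstituted (2S,3R)-dihydrobenzofuran F1. Ether-oxygen-directed ortho-lithiation of F1 (n-BuLi, TMEDA, Et2O, 0 °C) can only occur at C7, the one position next to O1, and i-PrOBpin then returns the route to 23.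

Step 10 may suffer erosion of syn selectivity, or retro-aldol and epimerisation at the acidic α-aryl centre under the amine/borinate conditions. The fallback sets out from acid 11. EDC·HCl/DMAP coupling with (S)-4-benzyl-1,3-thiazolidine-2-thione gives the N-acyl thiazolidinethione F2. Its chlorotitanium enolate (TiCl4, i-Pr2NEt, N-methyl-2-pyrrolidinone, CH2Cl2, −78 °C) should add to 7 through a non-chelated closed transition state to give the same (2S,3S) syn adduct, the thiazolidinethione aldol F3. NaBH4 (THF/H2O, 0 °C) then removes the thione auxiliary under milder conditions than an imide requires and rejoins the route at diol 17.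

Step 6 may fail through epimerisation or β-elimination at the α-alkoxy aldehyde, or through oligomerisation of the dialdehyde under amine catalysis. The fallback sets out from hydroxy ester 4 and closes ring C by olefin metathesis instead of carbonyl condensation:

- TEMPO/PhI(OAc)2 oxidation gives the aldehyde ester F4.
- Wittig methylenation (Ph3P=CH2, THF, −78 → 0 °C) gives the vinyl dioxolane ester F5.
- The lithium enolate (LDA, THF, −78 °C) is aminomethylated with Me2N=CH2+ I− to the Mannich base F6.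
- MeI converts F6 into the ammonium iodide F7, and DBU eliminates trimethylamine to give the 2-methylidene ester F8.
- Ring-closing metathesis with the second-generation Grubbs catalyst (H2IMes)(PCy3)Cl2Ru=CHPh (CH2Cl2, 40 °C) should give the cyclohexene ester F9.
- i-Bu2AlH (CH2Cl2, −78 °C) gives the allylic alcohol F10, and MnO2 (CH2Cl2, rt) returns the route to aldehyde 7.

**Further compounds**

F1 | step 13 | (2S,3R)-5-(3-TBSO-propyl)-2-(acetonide ring C unit)-3-[(trityloxy)methyl]-2,3-dihydro-1-benzofuran | c1cc(CCCO[Si](C)(C)C(C)(C)C)cc2c1O[C@H](C1=C[C@@H]3OC(C)(C)O[C@@H]3CC1)[C@H]2COC(c1ccccc1)(c1ccccc1)c1ccccc1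
F2 | step 10 | (4S)-4-benzyl-3-{[5-(3-TBSO-propyl)-2-fluorophenyl]acetyl}-1,3-thiazolidine-2-thione | O=C(Cc1cc(CCCO[Si](C)(C)C(C)(C)C)ccc1F)N1[C@@H](Cc2ccccc2)CSC1=S
F3 | step 10 | (4S)-4-benzyl-3-{(2S,3S)-2-[5-(3-TBSO-propyl)-2-fluorophenyl]-3-hydroxy-3-(acetonide ring C unit)propanoyl}-1,3-thiazolidine-2-thione | O=C([C@@H](c1cc(CCCO[Si](C)(C)C(C)(C)C)ccc1F)[C@H](O)C1=C[C@@H]2OC(C)(C)O[C@@H]2CC1)N1[C@@H](Cc2ccccc2)CSC1=S
F4 | step 6 | ethyl 4-[(4R,5R)-5-formyl-2,2-dimethyl-1,3-dioxolan-4-yl]butanoate | CCOC(=O)CCC[C@H]1OC(C)(C)O[C@H]1C=O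
F5 | step 6 | ethyl 4-[(4R,5S)-5-ethenyl-2,2-dimethyl-1,3-dioxolan-4-yl]butanoate | CCOC(=O)CCC[C@H]1OC(C)(C)O[C@H]1C=C
F6 | step 6 | ethyl 2-[(dimethylamino)methyl]-4-[(4R,5S)-5-ethenyl-2,2-dimethyl-1,3-dioxolan-4-yl]butanoate | CCOC(=O)C(CN(C)C)CC[C@H]1OC(C)(C)O[C@H]1C=C
F7 | step 6 | {2-(ethoxycarbonyl)-4-[(4R,5S)-5-ethenyl-2,2-dimethyl-1,3-dioxolan-4-yl]butyl}trimethylammonium iodide | CCOC(=O)C(C[N+](C)(C)C)CC[C@H]1OC(C)(C)O[C@H]1C=C.[I-]
F8 | step 6 | ethyl 4-[(4R,5S)-5-ethenyl-2,2-dimethyl-1,3-dioxolan-4-yl]-2-methylidenebutanoate | CCOC(=O)C(=C)CC[C@H]1OC(C)(C)O[C@H]1C=C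
F9 | step 6 | ethyl (3aS,7aR)-2,2-dimethyl-3a,6,7,7a-tetrahydro-1,3-benzodioxole-5-carboxylate | CCOC(=O)C1=C[C@@H]2OC(C)(C)O[C@@H]2CC1
F10 | step 6 | [(3aS,7aR)-2,2-dimethyl-3a,6,7,7a-tetrahydro-1,3-benzodioxol-5-yl]methanol | OCC1=C[C@@H]2OC(C)(C)O[C@@H]2CC1
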